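**Locants.** Upper flavan: O1, C2, C3, C4, C4a, C5–C8, C8a, with ring A (benzo ring), ring B (2-aryl group) and ring C (pyran). Lower flavan-3-ol: primed locants, with ring D (benzo ring), ring E (2'-aryl group) and ring F (pyran). Monomeric flavans 6–10 carry ordinary chroman locants. Compound numbers are those of the list after the steps.

## Analysis of the target

Target 16 is a biflavanoid: a 7-hydroxy-2-(4-hydroxyphenyl)chroman (rings A, B, C) is bonded through C4 to C8' of a (−)-epiafzelechin unit (6; rings D, E, F). It has four stereocentres in two remote pairs. C2 (S) and C4 (S) in ring C carry their aryl groups cis. C2' (R) and C3' (R) in ring F carry aryl and hydroxyl cis, exactly as in 6. The pairs are separated by ring D and the C4–C8' bond, so neither pair can be expected to control the other. The molecule has five phenols and one secondary alcohol. The free phenols are oxidisable, and C2–O1 and C2'–O1' are benzylic ethers that strong acid or forcing hydrogenolysis can open. C2' of a free-phenolic flavan-3-ol epimerises in hot base, and the C4–C8' diarylmethine bond is acid-labile. The difficulties are the crowded C4–C8' junction, which sits between O1' and the C7' oxygen, the choice of C8' over C6' on ring D, and the absolute configuration of C2 and C4 relative to a lower unit that is already fixed. The strategy rests on the absence of oxygen at C3. Ring C (O1, C2, C3, C4, C4a, C8a) is then a plain 2,4-cis-diarylchroman. That is the [4+2] adduct of a ring A ortho-quinone methide (O1=C8a–C4a=C4, with C4 already bearing C8') and the vinyl group of a 4-oxystyrene (C2=C3).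

## Retrosynthetic reasoning

**Protecting groups (16 ⇒ 15 ⇒ 14).** The five phenols are masked as benzyl ethers and the C3' hydroxyl as a silyl ether. Benzyl ethers survive aryllithium chemistry and mild acid and leave together in one hydrogenolysis. The silyl ether keeps the C3' oxygen from acting as a nucleophile towards C4 in the key step, and it is needed for the halogen–lithium exchange. The forward steps are desilylation and then hydrogenolysis.

**Ring C (14 ⇒ 12 + 5).** O1–C2 and C3–C4 are cut together. This is the only cut that removes a ring, two skeletal bonds and both upper stereocentres at once. It leaves an achiral two-carbon partner (5) and a diaryl carbinol (12) whose carbinol carbon is the future C4. Forward, a chiral Brønsted acid catalyst dehydrates 12 to the ortho-quinone methide 13, which must add 5 with 2-aryl regiochemistry, cis relative configuration and the correct face at C4. Cutting C4–C8' instead would require a bimolecular arylation at the most crowded carbon with no handle on C4 configuration.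

**Carbinol carbon to ring D (12 ⇒ 11 ⇒ 10 + 3).** The bond between the carbinol carbon and C8' is cut as aryl anion plus aldehyde. This places C8' regiochemistry on a well-understood electrophilic halogenation of ring D. The crowded bond is formed by addition of an sp2 carbanion to a formyl group, which tolerates hindrance. The ring A phenol travels as an allyl ether (11). A silyl ether in that position would sit five atoms from the new lithium alkoxide and could migrate, setting off uncontrolled quinone methide formation under basic conditions. The allyl group is inert to the aryllithium and is removed by zerovalent palladium without acid or fluoride, so the acid-labile carbinol and the C3' silyl ether are untouched. The carbinol configuration is irrelevant because that carbon becomes trigonal in 13.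

**Lower unit (10 ⇒ 9 ⇒ 8 ⇒ 7 ⇒ 6).** Aryllithium 10 comes from bromide 9 by halogen–lithium exchange. Bromide 9 comes from silyl ether 8 by bromination at C8, the ring D position flanked by only one benzyloxy group. Compounds 8 and 7 are the silylated and tribenzylated forms of natural 6, which supplies C2' and C3' ready-made.

**Small fragments (3 ⇒ 2 ⇒ 1; 5 ⇒ 4).** Aldehyde 3 comes from 1 by alkylation of the non-chelated 4-hydroxyl first (2) and the chelated 2-hydroxyl second. Styrene 5 comes from aldehyde 4 by methylenation.

## Alternatives that were turned down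

**Alternative 1:** Ring D is built rather than bought. The disconnection removes the benzene ring itself. C8' and one oxygenated neighbour come from the silyloxyalkyne A3, which hangs on C4 of a finished upper flavan. The other four carbons come from the cyclobutenone A2. Forward, heating opens A2 to a vinylketene, which adds [2+2] to the alkyne. The new vinylcyclobutenone opens again, and a 6π electrocyclisation and tautomerisation give the resorcinol derivative A1 (Danheiser-type benzannulation).
- For: the oxygen pattern of ring D and the position of the flavanyl group between two oxygens are fixed by construction. There is no C6'/C8' question and no bimolecular arylation at a crowded carbon. On regiocontrol it is stronger than the chosen route, which relies on the C8 preference of a bromination, and it does not depend on the supply of 6.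
- Against: A1 still lacks ring F, ring E, C2' and C3'. Annulating a 2,3-cis flavan-3-ol onto its free phenol needs C-alkylation at C4a', an asymmetric oxidation and an inversion at C3', which is well over six further steps on an advanced intermediate. A3 must already carry C2 and C4 in the right absolute sense, so the stereochemical problem is moved upstream, not solved. A2 is a labile partner used hot and in excess.
- Comparison: the chosen strategy takes the whole lower half from 6 and makes ring C with both of its stereocentres in one step.

**Alternative 2:** The cut is C4'–C4a' in ring F. The precursor A5 is the ring D aryl ether of an aryl(oxiranyl)methanol, so O1'–C2' is already in place and C3'/C4' are a terminal epoxide. Forward, a boron Lewis acid activates the epoxide and C4a' attacks its CH2 carbon (Friedel–Crafts, closing ring F in the endo sense). The epoxide oxygen becomes the C3' hydroxyl of A4.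
- For: only one ortho carbon of the ether (C4a') is free, so the ring closure is regiochemically unambiguous. C2' and C3' come from dependable asymmetric epoxidation, and the closure is intramolecular. It is also independent of 6.
- Against: A5 must contain the complete upper unit, including C2, C4 and the C4–C8' bond, none of which this key step helps to make. The benzylic ether O1'–C2' has to be formed with inversion on a phenol crowded by the flavanyl group. That ether competes with the epoxide for the Lewis acid, and ionisation there would scramble C2'. This is why ring E carries a pivalate, at the price of an extra deprotection. Closure at the internal epoxide carbon to a dihydrobenzofuran competes with the wanted endo mode.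
- Comparison: its key step forms one ring and one C–C bond and creates no stereocentre. The chosen step forms one ring, two bonds and two stereocentres.

**Alternative 3:** The cut is C4–C4a of ring C. The precursor A7 carries C2 already as a chiral 3-benzyloxyphenyl ether and has a carbinol next to ring D. Forward, a Lewis-acidic metal triflate ionises that carbinol. The tethered aryl ether attacks the cation through the carbon para to its benzyloxy group, closing ring C to A6.
- For: it uses the same highly stabilised cation as the chosen route but traps it intramolecularly. C2 is set beforehand by a dependable asymmetric reduction, and C4 follows under substrate control as the cis, diequatorial product. On control of C4 it is at least as strong as the chosen route, which needs a catalyst to pick a face.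
- Against: O1–C2 in A7 is a 4-alkoxybenzylic aryl ether that the same Lewis acid can ionise. C2 is then racemised or the aryloxy group is lost, and the information the closure relies on is lost with it. The arene can also close through the carbon between its two oxygens, giving the 5-benzyloxy isomer. A7 needs chain extension from C8', an asymmetric reduction and an invertive etherification at an SN1-prone benzylic carbinol, roughly five more steps.
- Comparison: the chosen strategy supplies C2 and C3 from achiral 5 in a single step. If face selection is imperfect, the two cis adducts are diastereomers and can be separated.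

Key step: step 9

Assumption: natural (−)-epiafzelechin (2R,3R) is taken as purchasable; the sense of induction of the phosphoric acid cannot be derived from first principles, so of its two equally available enantiomers the one that gives 14 is chosen by trial.

## Route

**Step 1**
Reactants: 1 2,4-dihydroxybenzaldehyde
Product: 2 4-(benzyloxy)-2-hydroxybenzaldehyde
Conditions: BnBr (1.05 equiv), NaHCO3, KI (cat.), MeCN, 80 °C
Reagents that add atoms: benzyl bromide, BrCc1ccccc1
Why: Williamson etherification; the 2-hydroxyl is held in a hydrogen bond to the formyl group, so the weak base ionises and alkylates only the more acidic 4-hydroxyl.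

**Step 2**
Reactants: 2 4-(benzyloxy)-2-hydroxybenzaldehyde
Product: 3 2-(allyloxy)-4-(benzyloxy)benzaldehyde
Conditions: allyl bromide, K2CO3, DMF, rt
Reagents that add atoms: allyl bromide, C=CCBr
Why: Williamson etherification of the remaining chelated phenol under a stronger base; the allyl ether is inert to aryllithium reagents and is later removed without acid or fluoride.

**Step 3**
Reactants: 4 4-(benzyloxy)benzaldehyde
Product: 5 4-benzyloxystyrene
Conditions: Ph3PCH3Br, KOtBu, THF, 0 °C to rt
Reagents that add atoms: methyltriphenylphosphonium bromide, C[P+](c1ccccc1)(c1ccccc1)c1ccccc1.[Br-]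
Why: Wittig methylenation of a non-enolisable aromatic aldehyde; the product is kept cold with a trace of radical inhibitor until use.

**Step 4**
Reactants: 6 (−)-epiafzelechin
Product: 7 (2R,3R)-5,7-bis(benzyloxy)-2-[4-(benzyloxy)phenyl]chroman-3-ol
Conditions: BnBr (3.3 equiv), K2CO3, DMF, argon, 0 °C to rt
Reagents that add atoms: benzyl bromide, BrCc1ccccc1
Why: Williamson etherification; carbonate ionises the three phenols but not the C3 alcohol, and low temperature with exclusion of air limits C-benzylation and base-induced epimerisation at C2, so both stereocentres are carried through unchanged.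

**Step 5**
Reactants: 7 (2R,3R)-5,7-bis(benzyloxy)-2-[4-(benzyloxy)phenyl]chroman-3-ol
Product: 8 (2R,3R)-5,7-bis(benzyloxy)-2-[4-(benzyloxy)phenyl]-3-(tert-butyldimethylsilyloxy)chroman
Conditions: TBSCl, imidazole, DMF, rt to 40 °C
Reagents that add atoms: tert-butyldimethylsilyl chloride, CC(C)(C)[Si](C)(C)Cl
Why: Imidazole-promoted silylation of the secondary alcohol; the ether removes the only acidic proton before the organolithium step.

**Step 6**
Reactants: 8 (2R,3R)-5,7-bis(benzyloxy)-2-[4-(benzyloxy)phenyl]-3-(tert-butyldimethylsilyloxy)chroman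
Product: 9 (2R,3R)-5,7-bis(benzyloxy)-2-[4-(benzyloxy)phenyl]-8-bromo-3-(tert-butyldimethylsilyloxy)chroman
Conditions: NBS (1.0 equiv), CH2Cl2, −78 °C to rt
Reagents that add atoms: N-bromosuccinimide, O=C1CCC(=O)N1Br
Why: Electrophilic aromatic bromination; the trioxygenated benzo ring is far more reactive than the mono-oxygenated 2-aryl ring, and C8 (between O1 and one benzyloxy group) is less shielded than C6 (between two benzyloxy groups), which is the usual outcome for 5,7-di-O-benzyl flavan-3-ols.

**Step 7**
Reactants: 9 (2R,3R)-5,7-bis(benzyloxy)-2-[4-(benzyloxy)phenyl]-8-bromo-3-(tert-butyldimethylsilyloxy)chroman; 3 2-(allyloxy)-4-(benzyloxy)benzaldehyde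
Product: 11 [2-(allyloxy)-4-(benzyloxy)phenyl][(2R,3R)-5,7-bis(benzyloxy)-2-(4-benzyloxyphenyl)-3-(tert-butyldimethylsilyloxy)chroman-8-yl]methanol (both carbinol epimers), via 8-lithiochroman 10 (not isolated)
Conditions: t-BuLi (2.0 equiv), THF, −78 °C; then 3, −78 to −40 °C; aq NH4Cl
Reagents that add atoms: none
Why: Bromine–lithium exchange at −78 °C is faster than deprotonation of the benzyl ethers, and the aryllithium adds 1,2 to the aldehyde; the new carbinol centre forms as a mixture, which does not matter because it becomes trigonal in step 9.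

**Step 8**
Reactants: 11 [2-(allyloxy)-4-(benzyloxy)phenyl][(2R,3R)-5,7-bis(benzyloxy)-2-(4-benzyloxyphenyl)-3-(tert-butyldimethylsilyloxy)chroman-8-yl]methanol
Product: 12 [4-(benzyloxy)-2-hydroxyphenyl][(2R,3R)-5,7-bis(benzyloxy)-2-(4-benzyloxyphenyl)-3-(tert-butyldimethylsilyloxy)chroman-8-yl]methanol (both carbinol epimers)
Conditions: Pd(PPh3)4 (5 mol%), morpholine (5 equiv), THF, rt; filtration through Et3N-deactivated silica
Reagents that add atoms: none
Why: Tsuji–Trost-type deallylation; zerovalent palladium ionises the aryl allyl ether to a π-allyl complex and the phenoxide, and morpholine captures the allyl group, so the conditions stay neutral to basic and the acid-labile diaryl carbinol, the silyl ether and the benzyl ethers remain.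

**Step 9**
Reactants: 12 [4-(benzyloxy)-2-hydroxyphenyl][(2R,3R)-5,7-bis(benzyloxy)-2-(4-benzyloxyphenyl)-3-(tert-butyldimethylsilyloxy)chroman-8-yl]methanol; 5 4-benzyloxystyrene
Product: 14 (2R,3R)-5,7-bis(benzyloxy)-8-[(2S,4S)-7-(benzyloxy)-2-(4-benzyloxyphenyl)chroman-4-yl]-2-(4-benzyloxyphenyl)-3-(tert-butyldimethylsilyloxy)chroman, via ortho-quinone methide 13 (not isolated)
Conditions: 3,3'-bis(2,4,6-triisopropylphenyl)-1,1'-binaphthyl-2,2'-diyl hydrogen phosphate (10 mol%, its enantiomer chosen for the 2S,4S adduct), 5 (3 equiv), 4 Å MS, toluene, 0 °C to rt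
Reagents that add atoms: none
Why: The phosphoric acid protonates the doubly benzylic hydroxyl of 12, and loss of water gives the E-configured ortho-quinone methide 13 (ring D anti to the carbonyl), whose exocyclic C4 is stabilised by ring A and by the trioxygenated ring D, so a weak acid suffices and stronger acids that would oligomerise 5 are avoided. The closest known reaction type is the Brønsted-acid-catalysed inverse-electron-demand hetero-Diels–Alder reaction of ortho-quinone methides from 2-hydroxybenzhydryl alcohols with styrenes, including chiral phosphoric acid versions. Ring C closes by an asynchronous [4+2] cycloaddition of the heterodiene O1=C8a–C4a=C4 with the vinyl group of 5: the CH2 terminus bonds to C4 first and the developing 4-benzyloxybenzylic cation is captured by O1, which gives the six-membered ring with O1–C2 and C3–C4 as the new bonds. Regioselectivity is secured by the 4-benzyloxy group, which makes CH2 the nucleophilic end so that only the 2-aryl chroman can form. C2 is set relative to C4 by the endo transition state of the E quinone methide, which places ring B and ring D cis; this is also the diequatorial, thermodynamically preferred arrangement should the O1–C2 closure be reversible. C4 is set in the absolute sense by the phosphate, which stays hydrogen-bonded to the quinone methide oxygen and shields one face of C4; C2' and C3' are too remote to do this, though they make the two possible cis adducts diastereomers that can be told apart and separated. The step also needs chemoselectivity for 5 over Friedel–Crafts attack by C6' of a second molecule, which the excess of the small, nucleophilic styrene and the two benzyloxy groups flanking C6' should secure, and the silyl ether keeps the C3' oxygen from adding to C4.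

**Step 10**
Reactants: 14 (2R,3R)-5,7-bis(benzyloxy)-8-[(2S,4S)-7-(benzyloxy)-2-(4-benzyloxyphenyl)chroman-4-yl]-2-(4-benzyloxyphenyl)-3-(tert-butyldimethylsilyloxy)chroman
Product: 15 (2R,3R)-5,7-bis(benzyloxy)-8-[(2S,4S)-7-(benzyloxy)-2-(4-benzyloxyphenyl)chroman-4-yl]-2-(4-benzyloxyphenyl)chroman-3-ol
Conditions: Bu4NF (1 M in THF), THF, 0 °C to rt
Reagents that add atoms: none
Why: Fluoride-mediated desilylation driven by the Si–F bond; benzyl ethers, both chroman rings and all four stereocentres are inert to fluoride.

**Step 11**
Reactants: 15 (2R,3R)-5,7-bis(benzyloxy)-8-[(2S,4S)-7-(benzyloxy)-2-(4-benzyloxyphenyl)chroman-4-yl]-2-(4-benzyloxyphenyl)chroman-3-ol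
Product: 16 (2R,3R)-8-[(2S,4S)-7-hydroxy-2-(4-hydroxyphenyl)chroman-4-yl]-2-(4-hydroxyphenyl)chroman-3,5,7-triol
Conditions: H2 (1 atm), Pd(OH)2/C (20 wt%), THF/MeOH 1:1, rt
Reagents that add atoms: none
Why: Hydrogenolysis of the five aryl benzyl ethers; these primary benzylic C–O bonds cleave much faster than the secondary, ring-bound benzylic ethers C2–O1 and C2'–O1', so the reaction is stopped once the benzyl groups are gone and no stereocentre is touched.

## Compound list

1 | 2,4-dihydroxybenzaldehyde | O=Cc1ccc(O)cc1O | starting material
2 | 4-(benzyloxy)-2-hydroxybenzaldehyde | O=Cc1ccc(OCc2ccccc2)cc1O | intermediate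
3 | 2-(allyloxy)-4-(benzyloxy)benzaldehyde | O=Cc1ccc(OCc2ccccc2)cc1OCC=C | intermediate
4 | 4-(benzyloxy)benzaldehyde | O=Cc1ccc(OCc2ccccc2)cc1 | starting material
5 | 4-benzyloxystyrene | C=Cc1ccc(OCc2ccccc2)cc1 | intermediate
6 | (−)-epiafzelechin, (2R,3R)-2-(4-hydroxyphenyl)chroman-3,5,7-triol | Oc1cc(O)c2c(c1)O[C@H](c1ccc(O)cc1)[C@H](O)C2 | starting material
7 | (2R,3R)-5,7-bis(benzyloxy)-2-[4-(benzyloxy)phenyl]chroman-3-ol | c3ccccc3COc1cc(OCc3ccccc3)c2c(c1)O[C@H](c1ccc(OCc3ccccc3)cc1)[C@H](O)C2 | intermediate
8 | (2R,3R)-5,7-bis(benzyloxy)-2-[4-(benzyloxy)phenyl]-3-(tert-butyldimethylsilyloxy)chroman | c3ccccc3COc1cc(OCc3ccccc3)c2c(c1)O[C@H](c1ccc(OCc3ccccc3)cc1)[C@H](O[Si](C)(C)C(C)(C)C)C2 | intermediate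
9 | (2R,3R)-5,7-bis(benzyloxy)-2-[4-(benzyloxy)phenyl]-8-bromo-3-(tert-butyldimethylsilyloxy)chroman | c3ccccc3COc1cc(OCc3ccccc3)c2c(c1Br)O[C@H](c1ccc(OCc3ccccc3)cc1)[C@H](O[Si](C)(C)C(C)(C)C)C2 | intermediate
10 | 8-lithio derivative of 8, [(2R,3R)-5,7-bis(benzyloxy)-2-(4-benzyloxyphenyl)-3-(tert-butyldimethylsilyloxy)chroman-8-yl]lithium | c3ccccc3COc1cc(OCc3ccccc3)c2c(c1[Li])O[C@H](c1ccc(OCc3ccccc3)cc1)[C@H](O[Si](C)(C)C(C)(C)C)C2 | intermediate (not isolated)
11 | [2-(allyloxy)-4-(benzyloxy)phenyl][(2R,3R)-5,7-bis(benzyloxy)-2-(4-benzyloxyphenyl)-3-(tert-butyldimethylsilyloxy)chroman-8-yl]methanol, both carbinol epimers | OC(c1ccc(OCc2ccccc2)cc1OCC=C)c1c(OCc2ccccc2)cc(OCc2ccccc2)c2c1O[C@H](c1ccc(OCc3ccccc3)cc1)[C@H](O[Si](C)(C)C(C)(C)C)C2 | intermediate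
12 | [4-(benzyloxy)-2-hydroxyphenyl][(2R,3R)-5,7-bis(benzyloxy)-2-(4-benzyloxyphenyl)-3-(tert-butyldimethylsilyloxy)chroman-8-yl]methanol, both carbinol epimers | OC(c1ccc(OCc2ccccc2)cc1O)c1c(OCc2ccccc2)cc(OCc2ccccc2)c2c1O[C@H](c1ccc(OCc3ccccc3)cc1)[C@H](O[Si](C)(C)C(C)(C)C)C2 | intermediate
13 | (E)-3-(benzyloxy)-6-{[(2R,3R)-5,7-bis(benzyloxy)-2-(4-benzyloxyphenyl)-3-(tert-butyldimethylsilyloxy)chroman-8-yl]methylidene}cyclohexa-2,4-dien-1-one | O=C1C=C(OCc2ccccc2)C=C/C1=C\c1c(OCc2ccccc2)cc(OCc2ccccc2)c2c1O[C@H](c1ccc(OCc3ccccc3)cc1)[C@H](O[Si](C)(C)C(C)(C)C)C2 | intermediate (not isolated)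
14 | (2R,3R)-5,7-bis(benzyloxy)-8-[(2S,4S)-7-(benzyloxy)-2-(4-benzyloxyphenyl)chroman-4-yl]-2-(4-benzyloxyphenyl)-3-(tert-butyldimethylsilyloxy)chroman | c6ccccc6COc1ccc([C@@H]2C[C@H](c3c(OCc5ccccc5)cc(OCc5ccccc5)c4c3O[C@H](c3ccc(OCc5ccccc5)cc3)[C@H](O[Si](C)(C)C(C)(C)C)C4)c3ccc(OCc5ccccc5)cc3O2)cc1 | intermediate
15 | (2R,3R)-5,7-bis(benzyloxy)-8-[(2S,4S)-7-(benzyloxy)-2-(4-benzyloxyphenyl)chroman-4-yl]-2-(4-benzyloxyphenyl)chroman-3-ol | c6ccccc6COc1ccc([C@@H]2C[C@H](c3c(OCc5ccccc5)cc(OCc5ccccc5)c4c3O[C@H](c3ccc(OCc5ccccc5)cc3)[C@H](O)C4)c3ccc(OCc5ccccc5)cc3O2)cc1 | intermediate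
16 | (2R,3R)-8-[(2S,4S)-7-hydroxy-2-(4-hydroxyphenyl)chroman-4-yl]-2-(4-hydroxyphenyl)chroman-3,5,7-triol | Oc1ccc([C@@H]2C[C@H](c3c(O)cc(O)c4c3O[C@H](c3ccc(O)cc3)[C@H](O)C4)c3ccc(O)cc3O2)cc1 | target

## Step count and least certain steps

Total: 11 steps. Longest linear sequence: 8 steps (steps 4–11, from 6). Steps 1–2 and step 3 are side branches.

**Step 9 (key step).** Two processes are most likely to fail.
- Face discrimination at C4 may be weak. Ring D stands perpendicular to the quinone methide and crowds both faces, and the substrate's own stereocentres are remote. The cis adduct epimeric at C2 and C4 would then accompany 14; being a diastereomer, it can be removed, but at a cost in material.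
- The strongly stabilised, hindered quinone methide may add 5 slowly. That leaves time for Friedel–Crafts self-condensation through C6' or for acid-induced oligomerisation of 5.

The fallback abandons the cycloaddition and takes C2 from the chiral pool. It sets out from 9 and comes back at 16. (S)-Liquiritigenin F1 (purchased) is benzylated (BnBr, K2CO3, acetone, rt, kept short to avoid opening of the flavanone ring) to (S)-7-(benzyloxy)-2-[4-(benzyloxy)phenyl]chroman-4-one F2. Aryllithium 10, made from 9 as in step 7 and transmetallated with CeCl3 to suppress enolisation, adds to the ketone to give the tertiary carbinol F3. Dehydration (MsCl, Et3N, CH2Cl2, 0 °C) gives the 4-aryl-2H-chromene F4, and Bu4NF gives its free alcohol F5. Hydrogenation over Pd(OH)2/C should then saturate C3=C4 from the face opposite ring B, which places H4 cis to H2 and the two aryl groups cis. It removes the benzyl ethers in the same operation, arriving at 16.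

**Step 7.** The hindered aryllithium 10 may be quenched by proton transfer, or may add sluggishly to the ortho-substituted aldehyde, so that reduced 8 is recovered. The fallback reverses the polarity and also makes steps 2 and 8 unnecessary. It sets out from 9 and comes back at 12. Aryllithium 10 is trapped with DMF to give the 8-carbaldehyde F6. Purchased 3-(benzyloxy)phenol F7 is converted with EtMgBr in CH2Cl2/toluene into bromomagnesium 3-(benzyloxy)phenoxide F8. F8 attacks F6 through its ortho carbon para to the benzyloxy group (ortho-specific hydroxyalkylation of a magnesium phenoxide through a six-membered chelate) and should give 12 directly.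

**Step 8.** The free-phenol carbinol 12 may ionise prematurely during deallylation or purification, because its cation is stabilised by five oxygen donors. Self-condensation or capture of the allyl fragment at carbon would follow. The fallback removes the protecting group from the plan. It sets out from 2 and 9 and comes back at 12. Compound 2 is deprotonated with NaH in THF to the sodium phenoxide F9, which is added to 10 at −78 °C and warmed slowly. Quenching with aqueous NH4Cl should give 12 without any allyl ether, and the crude product is taken straight into step 9.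

**Step 6.** Bromination may also occur at C6, or twice, because both free positions of ring D are activated by three oxygens. The fallback changes the point at which the halogen enters. It sets out from 7 and comes back at 9. Compound 7 is brominated before silylation (NBS, CH2Cl2, −78 °C) to the 8-bromo alcohol F10. Its free hydroxyl makes regioisomers easier to separate by crystallisation or chromatography. Silylation (TBSCl, imidazole, DMF) then gives 9.

## Further compounds

F1 | step 9 | (S)-liquiritigenin (purchased) | Oc1ccc([C@@H]2CC(=O)c3ccc(O)cc3O2)cc1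
F2 | step 9 | (S)-7-(benzyloxy)-2-[4-(benzyloxy)phenyl]chroman-4-one | c6ccccc6COc1ccc([C@@H]2CC(=O)c3ccc(OCc5ccccc5)cc3O2)cc1
F3 | step 9 | (2S)-7-(benzyloxy)-2-(4-benzyloxyphenyl)-4-[(2R,3R)-5,7-bis(benzyloxy)-2-(4-benzyloxyphenyl)-3-(tert-butyldimethylsilyloxy)chroman-8-yl]chroman-4-ol, C4 epimers | c6ccccc6COc1ccc([C@@H]2CC(O)(c3c(OCc5ccccc5)cc(OCc5ccccc5)c4c3O[C@H](c3ccc(OCc5ccccc5)cc3)[C@H](O[Si](C)(C)C(C)(C)C)C4)c3ccc(OCc5ccccc5)cc3O2)cc1
F4 | step 9 | (2R,3R)-5,7-bis(benzyloxy)-8-[(2S)-7-(benzyloxy)-2-(4-benzyloxyphenyl)-2H-chromen-4-yl]-2-(4-benzyloxyphenyl)-3-(tert-butyldimethylsilyloxy)chroman | c6ccccc6COc1ccc([C@@H]2C=C(c3c(OCc5ccccc5)cc(OCc5ccccc5)c4c3O[C@H](c3ccc(OCc5ccccc5)cc3)[C@H](O[Si](C)(C)C(C)(C)C)C4)c3ccc(OCc5ccccc5)cc3O2)cc1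
F5 | step 9 | (2R,3R)-5,7-bis(benzyloxy)-8-[(2S)-7-(benzyloxy)-2-(4-benzyloxyphenyl)-2H-chromen-4-yl]-2-(4-benzyloxyphenyl)chroman-3-ol | c6ccccc6COc1ccc([C@@H]2C=C(c3c(OCc5ccccc5)cc(OCc5ccccc5)c4c3O[C@H](c3ccc(OCc5ccccc5)cc3)[C@H](O)C4)c3ccc(OCc5ccccc5)cc3O2)cc1
F6 | step 7 | (2R,3R)-5,7-bis(benzyloxy)-2-[4-(benzyloxy)phenyl]-3-(tert-butyldimethylsilyloxy)chroman-8-carbaldehyde | O=Cc1c(OCc2ccccc2)cc(OCc2ccccc2)c2c1O[C@H](c1ccc(OCc3ccccc3)cc1)[C@H](O[Si](C)(C)C(C)(C)C)C2
F7 | step 7 | 3-(benzyloxy)phenol (purchased) | Oc1cccc(OCc2ccccc2)c1
F8 | step 7 | bromomagnesium 3-(benzyloxy)phenoxide | Br[Mg]Oc1cccc(OCc2ccccc2)c1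
F9 | step 8 | sodium 5-(benzyloxy)-2-formylphenoxide | [Na+].[O-]c1cc(OCc2ccccc2)ccc1C=O
F10 | step 6 | (2R,3R)-5,7-bis(benzyloxy)-2-[4-(benzyloxy)phenyl]-8-bromochroman-3-ol | c3ccccc3COc1cc(OCc3ccccc3)c2c(c1Br)O[C@H](c1ccc(OCc3ccccc3)cc1)[C@H](O)C2
A1 | alternative 1 | 2-[(2S,4S)-7-(benzyloxy)-2-(4-benzyloxyphenyl)chroman-4-yl]-5-(benzyloxy)-3-(triisopropylsilyloxy)phenol | c6ccccc6COc1ccc([C@@H]2C[C@H](c3c(O[Si](C(C)C)(C(C)C)C(C)C)cc(OCc5ccccc5)cc3O)c3ccc(OCc5ccccc5)cc3O2)cc1
A2 | alternative 1 | 3-(benzyloxy)cyclobut-2-en-1-one | O=C1CC(OCc2ccccc2)=C1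
A3 | alternative 1 | (2S,4R)-7-(benzyloxy)-2-(4-benzyloxyphenyl)-4-[(triisopropylsilyloxy)ethynyl]chroman (2,4-cis) | c6ccccc6COc1ccc([C@@H]2C[C@H](C#CO[Si](C(C)C)(C(C)C)C(C)C)c3ccc(OCc5ccccc5)cc3O2)cc1
A4 | alternative 2 | tetra-O-benzyl ring E pivalate of the target with free C3' hydroxyl | c6ccccc6COc1ccc([C@@H]2C[C@H](c3c(OCc5ccccc5)cc(OCc5ccccc5)c4c3O[C@H](c3ccc(OC(=O)C(C)(C)C)cc3)[C@H](O)C4)c3ccc(OCc5ccccc5)cc3O2)cc1
A5 | alternative 2 | (2S,4S)-7-(benzyloxy)-2-(4-benzyloxyphenyl)-4-{2,4-bis(benzyloxy)-6-[(R)-[(R)-oxiran-2-yl](4-pivaloyloxyphenyl)methoxy]phenyl}chroman | c6ccccc6COc1ccc([C@@H]2C[C@H](c3c(OCc5ccccc5)cc(OCc5ccccc5)cc3O[C@H](c3ccc(OC(=O)C(C)(C)C)cc3)[C@H]3CO3)c3ccc(OCc5ccccc5)cc3O2)cc1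
A6 | alternative 3 | penta-O-benzyl 3'-O-acetyl target | c6ccccc6COc1ccc([C@@H]2C[C@H](c3c(OCc5ccccc5)cc(OCc5ccccc5)c4c3O[C@H](c3ccc(OCc5ccccc5)cc3)[C@H](OC(C)=O)C4)c3ccc(OCc5ccccc5)cc3O2)cc1
A7 | alternative 3 | (2R,3R)-5,7-bis(benzyloxy)-2-(4-benzyloxyphenyl)-8-[(3S)-3-(3-benzyloxyphenoxy)-3-(4-benzyloxyphenyl)-1-hydroxypropyl]chroman-3-yl acetate, carbinol epimers | c6ccccc6COc1ccc([C@@H](Oc7cccc(OCc5ccccc5)c7)CC(O)c3c(OCc5ccccc5)cc(OCc5ccccc5)c4c3O[C@H](c3ccc(OCc5ccccc5)cc3)[C@H](OC(C)=O)C4)cc1
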